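The monomer in chains at the asked time is one amount, the chains that share it are the other, and their ratio is the average asked for.

common to all: D 14 mM
- midnight: Z 70 µM; G 63 µM; run made earlier
- spring: Z 70 µM; G 99 µM; run made earlier
- dusk: Z 140 µM; G 45 µM; run made earlier
- flask: Z 70 µM; G 45 µM; time 10 d

- midnight (time / d: X / %, D / %): 0.833: 11.1, 87.8; 2.50: 30.7, 68.3; 5.00: 49.8, 47.9; 8.00: 63.8, 34.1; 10.0: 69.6, 28.7
- spring (time / d: X / %, D / %): 0.833: 9.5, 90.2; 1.67: 18.2, 80.7; 3.00: 29.2, 69.7; 5.00: 42.4, 56.1; 10.0: 63.6, 34.8
- dusk (time / d: X / %, D / %): 2.08: 53.0, 47.5; 4.00: 71.0, 28.8; 6.00: 78.2, 20.1; 8.00: 81.2, 18.1; 10.0: 81.6, 17.7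

(readings scatter by 0.5 percentage points)

* whether the average number of monomer units in a chain (chains begun, living or dead) reaches 200 by 10 d (yes / no)
* average number of monomer units in a chain (chains begun, living or dead) at 10 d

- the average divides the monomer in chains by the number of chains begun, living and dead together
- what may be going on: D + Z -> Q + X; D + Q -> X + Q; X + Q -> D + Q; Z + G -> E; D -> J
- the earlier runs do not show the number of chains; that part of a forecast is a guess

So I turn the question round. The midnight run's X of 69.6% at 10.0 d, taken on the charge of D and divided by the length of 200, gives 48.7 µM, my chain allowance: the chains that this X can feed at the wanted length. The flask has midnight's Z and less G, 45 µM against 63 µM, and the spring run, with more G than midnight, ended lower in X at 63.6%. I therefore take midnight's X as a floor for the flask, and the allowance with it. If each G took one Z, 25.0 µM of chains would begin, and if none did, 70 µM. The allowance is more than the first and less than the second, so the answer hangs on the chain count.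

The forecast says yes, with an average of 211 from 48 µM of chains, and adds: “The chain count is inferred, not measured”.

    D + Z → Q + X (k = 1.01 L mol⁻¹ min⁻¹)
    D + Q → X + Q, rate k2*[Q]*[D] (k = 3.27 L mol⁻¹ min⁻¹)
    X + Q → D + Q, rate k3*[Q] as long as [X] is above zero (k = 0.00750 min⁻¹)
    Z + G → E (k = 228 L mol⁻¹ min⁻¹)
    D → J (k = 2.68 × 10⁻⁶ min⁻¹)

The flask gives yes with an average of 220, reaching the wanted length at 7.44 d, and it holds 0.0463 mM of Q, less than the allowance of 48.7 µM. In the flask, each step taken net, X is made 3.45 times as fast as it is used up at 3.32 d, and at 10.0 d still 1.54 times as fast, with X then at 72.8%.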